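**Plan**

- Retrosynthesis: the two bonds of the bridging CH2 (aryl–CH2 and CH2–dienone ring) are cut first, giving a formaldehyde equivalent, 2,6-dihydroxy-4-methoxyacetophenone and acetylfilicinic acid. The C-acetyl bond on the dienone ring is cut next. In the remaining 4,4-dimethylcyclohexane-1,3,5-trione (filicinic acid) ring, two ring bonds are cut: the bond from the quaternary C(CH3)2 carbon to the enol carbon on the bridge side, and the bond from the other enol carbon to the ring carbon that carries the acetyl group.
- Enabling feature: in that six-membered ring the C(CH3)2 carbon and one adjacent C–O carbon form a dimethylketene-like two-carbon unit (nucleophilic at the quaternary carbon, acylating at the carbonyl carbon). The other four ring carbons form an acetoacetyl unit of opposite polarity (acyl carbon at one end, enolate carbon at the other), which is diketene.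
- Forward order: the carbocycle is made first, in one operation, from a phenyl ester enolate and diketene (step 1). It is then C-acetylated (step 2); the two ring CH positions are equivalent by symmetry, so it is immaterial which takes the acetyl and which the bridge. The dienone ring is joined last through the methylene bridge to the aromatic ring, which is bought intact (step 3).
- Stereochemistry: the target has no stereocentre and no stereogenic double bond; it is a tautomeric β-triketone drawn in one enol form.

Key step: step 1

Remark: phenyl 2-methylpropanoate, diketene and 1-(2,6-dihydroxy-4-methoxyphenyl)ethan-1-one are taken as purchased, and every β-triketone is written in one enol form with the other tautomers implied.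

**Step 1**
Reactants: 1 phenyl 2-methylpropanoate; 2 diketene (4-methylideneoxetan-2-one)
Product: 5 filicinic acid (3,5-dihydroxy-4,4-dimethylcyclohexa-2,5-dien-1-one), via lithium ester enolate 3 (not isolated), via open-chain lithium enolate 4 (not isolated)
Conditions: LiN(iPr)2 (2.2 equiv), THF, −78 °C; 1 (2.2 equiv); 2 (1.0 equiv) added slowly, −78 → −30 °C; then 1 M HCl
Reagents that add atoms: none
Why: Proposed new method: the lithium enolate 3 is a dimethylketene equivalent, nucleophilic at its C(CH3)2 carbon and acylating at its phenoxycarbonyl carbon, and it should attack the strained lactone carbonyl of diketene, whose acyl–oxygen cleavage sets free the terminal enolate 4 at the former exocyclic methylene carbon; this carbon then closes onto the phenyl ester with loss of phenoxide, a tandem crossed Claisen–Dieckmann sequence that amounts to a (4+2) annulation. The closest known reaction types are the C-acetoacetylation of carbanions by diketene, the addition of phenyl ester enolates to ketones followed by internal acyl substitution with loss of phenoxide (β-lactone synthesis), and the Dieckmann closure of 3,5-dioxo ester enolates to cyclohexane-1,3,5-triones, which is also the last event in the base-induced trimerisation of dimethylketene. The six-membered ring closes in the 6-(enolendo)-exo-trig mode, helped by the gem-dimethyl group, and the product is held as its stable trione enolate. No stereocentre arises. The step needs acyl attack on diketene in preference to removal of its ring protons, C- in preference to O-acylation at the closure, and no loss of reacting enolate to the acidic product: the first rests on the ring strain and high acyl reactivity of the β-lactone at −78 °C, the second on the lithium counter-ion in THF without polar additive and on the fact that an enol lactone formed by O-attack is itself an active ester that phenoxide can reopen towards the far more stable trione enolate, and the third on the second equivalent of 3, which serves as sacrificial base.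

**Step 2**
Reactants: 5 filicinic acid
Product: 7 acetylfilicinic acid (2-acetyl-3,5-dihydroxy-4,4-dimethylcyclohexa-2,5-dien-1-one), via enol acetate 6 (not isolated)
Conditions: AcOH (1.0 equiv), N,N'-dicyclohexylcarbodiimide (1.1 equiv), 4-(dimethylamino)pyridine (1.2 equiv), CH2Cl2, 0 °C → rt; 1 M HCl wash
Reagents that add atoms: acetic acid, CC(=O)O
Why: Steglich-type O-acylation of the enol with the carbodiimide-activated acid followed by 4-(dimethylamino)pyridine-mediated O-to-C acyl migration is the standard C-acylation of cyclic 1,3-diones and should place the acetyl group on a ring CH flanked by two carbonyl groups, the two such positions of 5 being equivalent and the monoacyl product being held back from a second acylation as its more acidic, less nucleophilic enolate salt.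

**Step 3**
Reactants: 7 acetylfilicinic acid; 8 1-(2,6-dihydroxy-4-methoxyphenyl)ethan-1-one
Product: 11 2-acetyl-6-[(3-acetyl-2,4-dihydroxy-6-methoxyphenyl)methyl]-3,5-dihydroxy-4,4-dimethylcyclohexa-2,5-dien-1-one, via Mannich base 9 (not isolated), via exocyclic enetrione 10 (not isolated)
Conditions: Eschenmoser's salt (1.05 equiv), MeCN, 0 °C → rt; then 8 (1.5 equiv), NaOAc (1.1 equiv), 60 °C
Reagents that add atoms: N,N-dimethylmethylideneammonium iodide (Eschenmoser's salt), C=[N+](C)C.[I-]
Why: Mannich aminomethylation of the only remaining ring CH of 7, E1cB loss of dimethylamine to the 2-methylidene-1,3-dione 10 and Friedel–Crafts-type Michael addition of the electron-rich arene 8 at one of its two equivalent free positions is the established three-component methylene bridging of β-triketones with acylphloroglucinols, and making 9 before 8 is added should keep the cross-coupling ahead of the two symmetrical couplings; no stereocentre is formed.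

**Compound list**

1 | phenyl 2-methylpropanoate | CC(C)C(=O)Oc1ccccc1 | starting material
2 | diketene (4-methylideneoxetan-2-one) | C=C1CC(=O)O1 | starting material
3 | lithium 2-methyl-1-phenoxyprop-1-en-1-olate (lithium enolate of 1) | CC(C)=C(O[Li])Oc1ccccc1 | intermediate
4 | phenyl 5-(lithiooxy)-2,2-dimethyl-3-oxohex-5-enoate | C=C(O[Li])CC(=O)C(C)(C)C(=O)Oc1ccccc1 | intermediate
5 | filicinic acid (3,5-dihydroxy-4,4-dimethylcyclohexa-2,5-dien-1-one) | CC1(C)C(O)=CC(=O)C=C1O | intermediate
6 | 5-hydroxy-4,4-dimethyl-3-oxocyclohexa-1,5-dien-1-yl acetate | CC(=O)OC1=CC(=O)C(C)(C)C(O)=C1 | intermediate
7 | acetylfilicinic acid (2-acetyl-3,5-dihydroxy-4,4-dimethylcyclohexa-2,5-dien-1-one) | CC(=O)C1=C(O)C(C)(C)C(O)=CC1=O | intermediate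
8 | 1-(2,6-dihydroxy-4-methoxyphenyl)ethan-1-one | COc1cc(O)c(C(C)=O)c(O)c1 | starting material
9 | 2-acetyl-6-[(dimethylamino)methyl]-3,5-dihydroxy-4,4-dimethylcyclohexa-2,5-dien-1-one | CC(=O)C1=C(O)C(C)(C)C(O)=C(CN(C)C)C1=O | intermediate
10 | 2-acetyl-3-hydroxy-4,4-dimethyl-6-methylidenecyclohex-2-ene-1,5-dione | CC(=O)C1=C(O)C(C)(C)C(=O)C(=C)C1=O | intermediate
11 | 2-acetyl-6-[(3-acetyl-2,4-dihydroxy-6-methoxyphenyl)methyl]-3,5-dihydroxy-4,4-dimethylcyclohexa-2,5-dien-1-one | COc1cc(O)c(C(C)=O)c(O)c1CC1=C(O)C(C)(C)C(O)=C(C(C)=O)C1=O | target

**Step count and risks**

Total step count: 3. Longest linear sequence: 3 steps (1 → 5 → 7 → 11).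

Steps most likely to fail, riskiest first:

Step 1 (proposed new method). The ester enolate may act as a base towards diketene, leading to ring-proton abstraction and oligomerisation, or the ring may close through the enolate oxygen to an enol lactone instead of through carbon. The fallback uses known reaction types, stepwise instead of tandem, with an acid chloride in place of the β-lactone. It sets out from compound 1, whose lithium enolate is C-acylated at −78 °C with (2E)-3-methoxybut-2-enoyl chloride to give phenyl (4E)-5-methoxy-2,2-dimethyl-3-oxohex-4-enoate F1. This compound has no CH2 between two carbonyl groups and its remote oxygen is methylated, so neither enolate scrambling nor closure through oxygen is open to it. In a separate operation LiN(iPr)2 removes a proton from the terminal methyl group and the vinylogous enolate closes onto the phenyl ester (Dieckmann) to give 5-hydroxy-3-methoxy-6,6-dimethylcyclohexa-2,4-dien-1-one F2. Warm dilute HCl in THF hydrolyses the vinylogous methyl ester, and the route is rejoined at compound 5.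

Step 3. Reversal of the Mannich and Michael events may scramble the bridge towards the two symmetrical methylene-bis compounds, and the enetrione may add to itself. The fallback reverses the roles of the partners. It sets out from compound 8, which is aminomethylated with Eschenmoser's salt to 1-{3-[(dimethylamino)methyl]-2,6-dihydroxy-4-methoxyphenyl}ethan-1-one F3. Heating this with compound 7 in dioxane at about 100 °C should expel dimethylamine and give, in low stationary concentration, the ortho-quinone methide 2-acetyl-3-hydroxy-5-methoxy-6-methylidenecyclohexa-2,4-dien-1-one F4, which is trapped by the enol carbon of 7. The route is rejoined at the target, compound 11.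

Step 2. The acyl shift from oxygen to carbon may stall at the enol ester 6, or a second acetyl group may enter at the other ring CH. The fallback is a Lewis acid route with no enol ester and no acyl-transfer catalyst. It sets out from compound 5, which is C-acylated directly in a Friedel–Crafts manner with acetyl chloride and AlCl3 in nitrobenzene, the product staying bound to the Lewis acid until aqueous HCl work-up and so resisting a second acylation. It comes back at compound 7 and makes no compound outside the list (F0).

**Further compounds**

F1 | step 1 | phenyl (4E)-5-methoxy-2,2-dimethyl-3-oxohex-4-enoate | CO/C(C)=C/C(=O)C(C)(C)C(=O)Oc1ccccc1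
F2 | step 1 | 5-hydroxy-3-methoxy-6,6-dimethylcyclohexa-2,4-dien-1-one | COC1=CC(=O)C(C)(C)C(O)=C1
F3 | step 3 | 1-{3-[(dimethylamino)methyl]-2,6-dihydroxy-4-methoxyphenyl}ethan-1-one | COc1cc(O)c(C(C)=O)c(O)c1CN(C)C
F4 | step 3 | 2-acetyl-3-hydroxy-5-methoxy-6-methylidenecyclohexa-2,4-dien-1-one | COC1=CC(O)=C(C(C)=O)C(=O)C1=C
F0 | step 2 | none | none
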